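The route rests on cutting the piperidine ring at N1'–C6' and C5'–C6': C6' is an unsubstituted CH2 on nitrogen, three methylenes removed from the benzylic stereocentre C2', so it can be delivered by carbon monoxide. Rhodium-catalysed linear hydroformylation of an (R)-N-Boc homoallylic amine carrying the protected phloroglucinol ring (the future ring A) on C2', followed in the same flask by N-cyclisation and dehydration, forges both bonds and the six-membered ring as an ene-carbamate without touching C2'. The precursor is made by allylation of a tert-butanesulfinyl imine; the pyranone ring C with its phenyl group is annulated last by a second carbonylation.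

Key step: step 6

Remark: piperidine atoms are numbered N1', C2' (the stereocentre, R in the target) to C6'; the Grignard allylation is assumed to follow the magnesium-chelated chair model usual for tert-butanesulfinyl aldimines in CH2Cl2, which assigns the (S)-sulfinamide to the (R)-amine.

Step 1
Reactants: 1 2,4,6-trihydroxybenzaldehyde
Product: 2 2,6-dihydroxy-4-methoxybenzaldehyde
Conditions: Me2SO4 (1.0 equiv), K2CO3 (1.0 equiv), acetone, 0 °C to rt
Reagents that add atoms: dimethyl sulfate COS(=O)(=O)OC
Why: Williamson O-methylation with one equivalent of electrophile should go to the 4-OH, the most acidic hydroxyl and the only one not held in a hydrogen bond to the formyl oxygen.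

Step 2
Reactants: 2 2,6-dihydroxy-4-methoxybenzaldehyde
Product: 3 2,6-bis(benzyloxy)-4-methoxybenzaldehyde
Conditions: BnBr (2.5 equiv), K2CO3 (3 equiv), DMF, 60 °C
Reagents that add atoms: benzyl bromide BrCc1ccccc1
Why: Williamson O-benzylation in a dipolar aprotic solvent with mild heating should overcome the hydrogen bonding of both ortho-phenols, and benzyl ethers tolerate the Grignard, acid and syngas steps and fall in the later hydrogenation.

Step 3
Reactants: 3 2,6-bis(benzyloxy)-4-methoxybenzaldehyde; 4 (S)-tert-butanesulfinamide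
Product: 5 (S)-N-[(E)-[2,6-bis(benzyloxy)-4-methoxyphenyl]methylidene]-2-methylpropane-2-sulfinamide
Conditions: Ti(OEt)4 (2 equiv), THF, 65 °C
Reagents that add atoms: none
Why: Lewis-acid-mediated condensation of a sulfinamide with an aldehyde, in which Ti(OEt)4 activates the hindered, electron-rich formyl group and takes up the water, should give the E-imine with sulfur configuration unchanged.

Step 4
Reactants: 5 (S)-N-[(E)-[2,6-bis(benzyloxy)-4-methoxyphenyl]methylidene]-2-methylpropane-2-sulfinamide; 6 allylmagnesium bromide
Product: 7 (S)-N-[(1R)-1-[2,6-bis(benzyloxy)-4-methoxyphenyl]but-3-en-1-yl]-2-methylpropane-2-sulfinamide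
Conditions: allylmagnesium bromide (1 M in Et2O, 2 equiv), CH2Cl2, −78 °C; aq NH4Cl
Reagents that add atoms: none
Why: 1,2-addition of an allyl Grignard reagent to an N-sulfinyl aldimine through a six-membered chair transition state with magnesium on the sulfinyl oxygen and tert-butyl and aryl equatorial should, for (S)-configured sulfur, deliver allyl to the Re face and set C2' as R; any minor diastereomer is removed by chromatography.

Step 5
Reactants: 7 (S)-N-[(1R)-1-[2,6-bis(benzyloxy)-4-methoxyphenyl]but-3-en-1-yl]-2-methylpropane-2-sulfinamide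
Product: 9 tert-butyl N-[(1R)-1-[2,6-bis(benzyloxy)-4-methoxyphenyl]but-3-en-1-yl]carbamate, via primary amine 8 (not isolated)
Conditions: HCl (4 M in dioxane, 2 equiv), MeOH, 0 °C; evaporate; then Boc2O, NaHCO3, THF/H2O, rt
Reagents that add atoms: di-tert-butyl dicarbonate CC(C)(C)OC(=O)OC(=O)OC(C)(C)C
Why: acid methanolysis of the N–S bond followed by carbamate formation (N-acylation) should give the Boc amine, the short cold exposure to HCl keeping the electron-rich benzylic C–N bond from ionising so that C2' is carried over unchanged.

Step 6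
Reactants: 9 tert-butyl N-[(1R)-1-[2,6-bis(benzyloxy)-4-methoxyphenyl]but-3-en-1-yl]carbamate; 10 carbon monoxide
Product: 13 tert-butyl (2R)-2-[2,6-bis(benzyloxy)-4-methoxyphenyl]-3,4-dihydro-2H-pyridine-1-carboxylate, via linear aldehyde 11 (not isolated), via cyclic hemiaminal 12 (not isolated)
Conditions: Rh(acac)(CO)2 (2 mol %), BIPHEPHOS (4 mol %), CO/H2 (1:1, 4 bar), THF, 65 °C; vent, then PPTS (5 mol %), 65 °C
Reagents that add atoms: none
Why: A hydride of monovalent rhodium chelated by the bisphosphite inserts the C4'=C5' alkene with the metal ending on the terminal carbon, migratory CO insertion makes the C5'–C6' bond and H2 cleaves the acyl to aldehyde 11; the carbamate N–H then adds to this carbonyl to give hemiaminal 12, which loses water (finished by the trace of acid) to the ene-carbamate. The closest known reaction type is the rhodium–bisphosphite cyclohydrocarbonylation of N-carbamoyl homoallylic amines to six-membered cyclic ene-carbamates. The piperidine ring closes by 6-exo-trig attack of N1' on the C6' carbonyl. No stereocentre is created, because the hemiaminal centre at C6' is erased on dehydration, and C2' keeps its configuration since no bond to it is made or broken and C6' becomes electrophilic only after the alkene is gone, which rules out a cationic aza-Cope pathway. The step needs linear rather than branched CO delivery and must outrun alkene isomerisation and hydrogenation; the wide-bite-angle ligand acting on an unhindered monosubstituted alkene secures the former and the mild syngas pressure the latter, while the benzyl ethers and the Boc group are inert and, with the phenols capped, the carbamate nitrogen is the only nucleophile placed to form a six-membered ring.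

Step 7
Reactants: 13 tert-butyl (2R)-2-[2,6-bis(benzyloxy)-4-methoxyphenyl]-3,4-dihydro-2H-pyridine-1-carboxylate
Product: 14 tert-butyl (2R)-2-(2,6-dihydroxy-4-methoxyphenyl)piperidine-1-carboxylate
Conditions: H2 (1 atm), 10% Pd/C, EtOAc/MeOH, rt
Reagents that add atoms: none
Why: heterogeneous catalytic hydrogenation should saturate the C5'=C6' ene-carbamate and hydrogenolyse both aryl benzyl ethers in one operation, while the N-Boc benzylic C2'–N bond survives at ambient pressure and C2', which is not allylic, cannot epimerise.

Step 8
Reactants: 14 tert-butyl (2R)-2-(2,6-dihydroxy-4-methoxyphenyl)piperidine-1-carboxylate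
Product: 15 5-methoxy-2-[(2R)-1-methylpiperidin-2-yl]benzene-1,3-diol
Conditions: LiAlH4 (6 equiv), THF, 0 °C then reflux; aq potassium sodium tartrate, extraction at pH 8–9
Reagents that add atoms: none
Why: hydride reduction of a carbamate to an N-methyl amine should proceed after the two phenols have been converted into inert aluminium phenoxides (hence the excess), tert-butoxide being expelled and the carbonyl carbon reduced to CH3 with C2' untouched.

Step 9
Reactants: 15 5-methoxy-2-[(2R)-1-methylpiperidin-2-yl]benzene-1,3-diol
Product: 16 4-iodo-5-methoxy-2-[(2R)-1-methylpiperidin-2-yl]benzene-1,3-diol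
Conditions: NIS (1.0 equiv), CF3CO2H (1.05 equiv), MeCN, −20 °C; aq Na2S2O3/NaHCO3
Reagents that add atoms: N-iodosuccinimide O=C1CCC(=O)N1I
Why: electrophilic aromatic iodination should stop at the mono-iodide with one equivalent at low temperature, the two free ring positions being equivalent (each flanked by an OH and the OMe) so that no regiochemical question arises, and protonation shields the tertiary amine from N-iodination.

Step 10
Reactants: 16 4-iodo-5-methoxy-2-[(2R)-1-methylpiperidin-2-yl]benzene-1,3-diol; 17 phenylacetylene; 10 carbon monoxide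
Product: 20 7-hydroxy-5-methoxy-8-[(2R)-1-methylpiperidin-2-yl]-2-phenyl-4H-chromen-4-one, via alkynyl ketone 18 (not isolated), via enaminone 19 (not isolated)
Conditions: PdCl2(PPh3)2 (5 mol %), CO (10 bar), Et2NH, DMF, 80 °C
Reagents that add atoms: none
Why: copper-free carbonylative Sonogashira-type coupling (oxidative addition of the C–I bond to zerovalent palladium, CO insertion, alkynylation) should give ynone 18, diethylamine adds to it to form enaminone 19, and the only phenol ortho to the acyl group displaces the amine in a 6-endo addition–elimination that closes pyranone ring C and leaves the other phenol as the 7-OH.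

Compound list
1 | 2,4,6-trihydroxybenzaldehyde | O=Cc1c(O)cc(O)cc1O | starting material
2 | 2,6-dihydroxy-4-methoxybenzaldehyde | COc1cc(O)c(C=O)c(O)c1 | intermediate
3 | 2,6-bis(benzyloxy)-4-methoxybenzaldehyde | COc1cc(OCc2ccccc2)c(C=O)c(OCc2ccccc2)c1 | intermediate
4 | (S)-tert-butanesulfinamide | CC(C)(C)[S@@](N)=O | starting material
5 | (S)-N-[(E)-[2,6-bis(benzyloxy)-4-methoxyphenyl]methylidene]-2-methylpropane-2-sulfinamide | COc1cc(OCc2ccccc2)c(/C=N/[S@@](=O)C(C)(C)C)c(OCc2ccccc2)c1 | intermediate
6 | allylmagnesium bromide | C=CC[Mg]Br | starting material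
7 | (S)-N-[(1R)-1-[2,6-bis(benzyloxy)-4-methoxyphenyl]but-3-en-1-yl]-2-methylpropane-2-sulfinamide | COc1cc(OCc2ccccc2)c([C@H](N[S@@](=O)C(C)(C)C)CC=C)c(OCc2ccccc2)c1 | intermediate
8 | (1R)-1-[2,6-bis(benzyloxy)-4-methoxyphenyl]but-3-en-1-amine (present as its hydrochloride) | COc1cc(OCc2ccccc2)c([C@H](N)CC=C)c(OCc2ccccc2)c1 | intermediate
9 | tert-butyl N-[(1R)-1-[2,6-bis(benzyloxy)-4-methoxyphenyl]but-3-en-1-yl]carbamate | COc1cc(OCc2ccccc2)c([C@H](NC(=O)OC(C)(C)C)CC=C)c(OCc2ccccc2)c1 | intermediate
10 | carbon monoxide | [C-]#[O+] | starting material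
11 | tert-butyl N-[(1R)-1-[2,6-bis(benzyloxy)-4-methoxyphenyl]-5-oxopentyl]carbamate | COc1cc(OCc2ccccc2)c([C@H](NC(=O)OC(C)(C)C)CCCC=O)c(OCc2ccccc2)c1 | intermediate
12 | tert-butyl (2R)-2-[2,6-bis(benzyloxy)-4-methoxyphenyl]-6-hydroxypiperidine-1-carboxylate (both C6 epimers) | COc1cc(OCc2ccccc2)c([C@H]2CCCC(O)N2C(=O)OC(C)(C)C)c(OCc2ccccc2)c1 | intermediate
13 | tert-butyl (2R)-2-[2,6-bis(benzyloxy)-4-methoxyphenyl]-3,4-dihydro-2H-pyridine-1-carboxylate | COc1cc(OCc2ccccc2)c([C@H]2CCC=CN2C(=O)OC(C)(C)C)c(OCc2ccccc2)c1 | intermediate
14 | tert-butyl (2R)-2-(2,6-dihydroxy-4-methoxyphenyl)piperidine-1-carboxylate | COc1cc(O)c([C@H]2CCCCN2C(=O)OC(C)(C)C)c(O)c1 | intermediate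
15 | 5-methoxy-2-[(2R)-1-methylpiperidin-2-yl]benzene-1,3-diol | COc1cc(O)c([C@H]2CCCCN2C)c(O)c1 | intermediate
16 | 4-iodo-5-methoxy-2-[(2R)-1-methylpiperidin-2-yl]benzene-1,3-diol | COc1cc(O)c([C@H]2CCCCN2C)c(O)c1I | intermediate
17 | phenylacetylene | C#Cc1ccccc1 | starting material
18 | 1-[2,4-dihydroxy-6-methoxy-3-[(2R)-1-methylpiperidin-2-yl]phenyl]-3-phenylprop-2-yn-1-one | COc1cc(O)c([C@H]2CCCCN2C)c(O)c1C(=O)C#Cc1ccccc1 | intermediate
19 | 3-(diethylamino)-1-[2,4-dihydroxy-6-methoxy-3-[(2R)-1-methylpiperidin-2-yl]phenyl]-3-phenylprop-2-en-1-one (alkene geometry not defined) | COc1cc(O)c([C@H]2CCCCN2C)c(O)c1C(=O)C=C(N(CC)CC)c1ccccc1 | intermediate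
20 | 7-hydroxy-5-methoxy-8-[(2R)-1-methylpiperidin-2-yl]-2-phenyl-4H-chromen-4-one | COc1cc(O)c([C@H]2CCCCN2C)c2oc(-c3ccccc3)cc(=O)c12 | target

Total step count: 10. Longest linear sequence: 10 steps (1 to 20).

Steps most likely to fail

Step 10. The process at risk is the carbonylative annulation. The coupling may proceed without CO uptake and close 5-endo to a benzofuran, or the ynone may close 5-exo to an aurone. Oxidative addition may be slow at the electron-rich, doubly ortho-substituted iodide. Heat and base may epimerise C2' through reversible retro-Mannich opening to an ortho-quinone methide. The fallback sets out from 15, returns at 20, and also bypasses the iodination of step 9. Friedel–Crafts C-acetylation of 15 (Ac2O, BF3·OEt2, then aqueous NaOH to cleave any phenyl acetate) at the single type of free ring position should give 1-[2,4-dihydroxy-6-methoxy-3-[(2R)-1-methylpiperidin-2-yl]phenyl]ethan-1-one F1. Its polyanion (LiN(SiMe3)2 in excess, THF, −78 °C) is C-benzoylated with benzoyl chloride in a Claisen-type acylation to 1-[2,4-dihydroxy-6-methoxy-3-[(2R)-1-methylpiperidin-2-yl]phenyl]-3-phenylpropane-1,3-dione F2. Acid-catalysed cyclodehydration (AcOH, cat. H2SO4, 60 °C) through the only phenol ortho to the acyl group then closes ring C to give 20.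

Step 6. The process at risk is the hydroformylation–cyclisation cascade. CO may be delivered to the branched position, the alkene may isomerise or be hydrogenated, or the cyclisation may stall because the carbamate nitrogen sits next to the doubly ortho-substituted aryl group. The fallback sets out from 9 and returns at 14. N-Allylation of 9 (NaH, allyl bromide, DMF, 0 °C to rt) should give tert-butyl N-[(1R)-1-[2,6-bis(benzyloxy)-4-methoxyphenyl]but-3-en-1-yl]-N-(prop-2-en-1-yl)carbamate F3. Ring-closing metathesis with the second-generation Grubbs catalyst (CH2Cl2, 40 °C) closes the ring to tert-butyl (2R)-2-[2,6-bis(benzyloxy)-4-methoxyphenyl]-3,6-dihydro-2H-pyridine-1-carboxylate F4, in which C6' stems from allyl bromide. The hydrogenation conditions of step 7 then convert F4 into 14.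

Step 4. The process at risk is facial control: the ortho-benzyloxy groups may compete with the sulfinyl oxygen for magnesium and erode or invert the selectivity. The fallback sets out from 3 and returns at 8, and replaces chelation control by an open transition state with the antipodal auxiliary. Condensation of 3 with (R)-tert-butanesulfinamide (Ti(OEt)4, THF, 65 °C) gives (R)-N-[(E)-[2,6-bis(benzyloxy)-4-methoxyphenyl]methylidene]-2-methylpropane-2-sulfinamide F5. Barbier allylation with allyl bromide and zinc dust in HMPA/H2O follows; the strongly coordinating solvent suppresses chelation, so allyl should attack the face anti to tert-butyl of the s-cis sulfinimine and give (R)-N-[(1R)-1-[2,6-bis(benzyloxy)-4-methoxyphenyl]but-3-en-1-yl]-2-methylpropane-2-sulfinamide F6. HCl/MeOH cleavage of F6 gives 8, which is Boc-protected as in step 5.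

Further compounds
F1 | step 10 | 1-[2,4-dihydroxy-6-methoxy-3-[(2R)-1-methylpiperidin-2-yl]phenyl]ethan-1-one | COc1cc(O)c([C@H]2CCCCN2C)c(O)c1C(C)=O
F2 | step 10 | 1-[2,4-dihydroxy-6-methoxy-3-[(2R)-1-methylpiperidin-2-yl]phenyl]-3-phenylpropane-1,3-dione | COc1cc(O)c([C@H]2CCCCN2C)c(O)c1C(=O)CC(=O)c1ccccc1
F3 | step 6 | tert-butyl N-[(1R)-1-[2,6-bis(benzyloxy)-4-methoxyphenyl]but-3-en-1-yl]-N-(prop-2-en-1-yl)carbamate | COc1cc(OCc2ccccc2)c([C@H](N(CC=C)C(=O)OC(C)(C)C)CC=C)c(OCc2ccccc2)c1
F4 | step 6 | tert-butyl (2R)-2-[2,6-bis(benzyloxy)-4-methoxyphenyl]-3,6-dihydro-2H-pyridine-1-carboxylate | COc1cc(OCc2ccccc2)c([C@H]2CC=CCN2C(=O)OC(C)(C)C)c(OCc2ccccc2)c1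
F5 | step 4 | (R)-N-[(E)-[2,6-bis(benzyloxy)-4-methoxyphenyl]methylidene]-2-methylpropane-2-sulfinamide | COc1cc(OCc2ccccc2)c(/C=N/[S@](=O)C(C)(C)C)c(OCc2ccccc2)c1
F6 | step 4 | (R)-N-[(1R)-1-[2,6-bis(benzyloxy)-4-methoxyphenyl]but-3-en-1-yl]-2-methylpropane-2-sulfinamide | COc1cc(OCc2ccccc2)c([C@H](N[S@](=O)C(C)(C)C)CC=C)c(OCc2ccccc2)c1
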